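Locants follow the drimane skeleton: ring A is C1‑C2‑C3‑C4‑C5‑C10, ring B is C5‑C6‑C7‑C8‑C9‑C10, C11 is the oxymethylene carbon on C9 and C12 the exocyclic methylene carbon on C8; C3 carries OH, C4 two methyls, C10 one.
Cuts, in order: the C11–O aryl ether; C6=C7 back to a C7 ketal; then C8–C9 and C1–C10 in one operation, which opens both rings to an acyclic C5‑branched cyclopropanol; further back C7–C8, the C1 methylene, C10–CH3 and C9–C11.
Enabling feature: C3 is an oxidised carbon two atoms from C1, so a C3 cyclopropanol is a latent C1 radical; C10 is the β‑carbon of the C9–C11 enoate and C8 is an alkyne carbon, so ring A (C1–C10) and then ring B (C9–C8) can close in one radical chain.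
Forward: the cyclopentene of (S)‑α‑campholenic aldehyde supplies C2–C7 with the gem‑dimethyl group and C5, and its side chain becomes C10–C9 (ynoate, then Z‑enoate); ozonolysis opens the ring to the C3 ketone and C7 aldehyde, the alkynyl ketal and cyclopropanol follow, the bicyclisation forms ring A then ring B, the C7 ketone becomes C6=C7 and umbelliferone is attached last.
Stereochemistry: C5 comes from the chiral pool; C10 is relayed from C5 by allylic 1,3‑strain in the Z‑enoate (trans fusion); C9 is set in the closure of ring B (equatorial ester); C3 is set by equatorial hydride delivery (axial alcohol).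

Key step: step 10

Remark: (S)‑α‑campholenic aldehyde is taken as a purchasable chiral‑pool aldehyde of high enantiomeric purity (it is the ZnBr2 isomerisation product of (1R,5R)‑α‑pinene oxide).

Step 1
Reactants: 1 (S)‑α‑campholenic aldehyde
Product: 2 2‑[(1S)‑2,2,3‑trimethylcyclopent‑3‑en‑1‑yl]ethenyl trifluoromethanesulfonate (E/Z mixture)
Conditions: Tf2O, 2,6‑di‑tert‑butyl‑4‑methylpyridine, CH2Cl2, 0 → 40 °C
Reagents that add atoms: trifluoromethanesulfonic anhydride, O=S(=O)(OS(=O)(=O)C(F)(F)F)C(F)(F)F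
Why: Enol triflate formation from an aldehyde (O‑sulfonylation, then loss of the only enolisable proton to the hindered pyridine) gives the primary vinyl triflate and leaves the ring alkene and the C5 stereocentre untouched.

Step 2
Reactants: 2 vinyl triflate
Product: 4 methyl 3‑[(1S)‑2,2,3‑trimethylcyclopent‑3‑en‑1‑yl]prop‑2‑ynoate, via lithium acetylide 3 (not isolated)
Conditions: LiN(i‑Pr)2 (2.3 equiv), THF, −78 → −20 °C; then ClCO2Me, −78 °C, cold quench
Reagents that add atoms: methyl chloroformate, COC(=O)Cl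
Why: Base‑induced elimination of the vinyl triflate (anti‑E2 for the Z isomer, α‑elimination with 1,2‑shift for the E isomer) gives the alkyne, which the second equivalent of amide holds as the acetylide until it is C‑acylated by the chloroformate; the acetylide protects the propargylic C5–H from deprotonation.

Step 3
Reactants: 4 ynoate
Product: 5 methyl (2Z)‑3‑[(1S)‑2,2,3‑trimethylcyclopent‑3‑en‑1‑yl]but‑2‑enoate
Conditions: Me2CuLi (from MeLi and CuI), THF, −78 °C; MeOH quench at −78 °C
Reagents that add atoms: lithium dimethylcuprate, [Li+].C[Cu-]C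
Why: Conjugate syn‑carbocupration of an ynoate by a Gilman cuprate, protonated cold with retention, puts the new methyl trans to the ester, so C5 ends cis to CO2Me (Z).

Step 4
Reactants: 5 Z‑enoate
Product: 7 methyl (2Z,4S)‑3,5,5‑trimethyl‑6‑oxo‑4‑(2‑oxoethyl)hept‑2‑enoate, via ozonide 6 (not isolated)
Conditions: O3, CH2Cl2, −78 °C (Sudan Red 7B end point); then PPh3, −78 °C → rt
Reagents that add atoms: ozone, [O-][O+]=O
Why: Ozonolysis with reductive work‑up cleaves the electron‑rich trisubstituted ring alkene much faster than the conjugated enoate and gives the C3 methyl ketone and the C7 aldehyde.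

Step 5
Reactants: 7 keto aldehyde; 8 trimethylsilylacetylene
Product: 9 methyl (2Z,4S)‑4‑[2‑hydroxy‑4‑(trimethylsilyl)but‑3‑yn‑1‑yl]‑3,5,5‑trimethyl‑6‑oxohept‑2‑enoate (both C7 epimers)
Conditions: 8, n‑BuLi, THF, −78 °C; then 7, −78 °C
Reagents that add atoms: none
Why: 1,2‑Addition of a lithium acetylide at low temperature takes the unhindered aldehyde far faster than the ketone beside the quaternary C4 or the β,β‑disubstituted enoate; the C7 carbinol forms as both epimers, which are merged by the next oxidation.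

Step 6
Reactants: 9 propargylic alcohol
Product: 10 methyl (2Z,4S)‑3,5,5‑trimethyl‑6‑oxo‑4‑[2‑oxo‑4‑(trimethylsilyl)but‑3‑yn‑1‑yl]hept‑2‑enoate
Conditions: Dess–Martin periodinane, NaHCO3, CH2Cl2, 0 °C → rt
Reagents that add atoms: none
Why: Dess–Martin oxidation of a secondary propargylic alcohol gives the ynone under buffered conditions that spare the enoate, the ketone and the C–Si bond.

Step 7
Reactants: 10 keto ynone
Product: 11 methyl (2Z,4S)‑3,5,5‑trimethyl‑6‑oxo‑4‑({2‑[(trimethylsilyl)ethynyl]‑1,3‑dioxolan‑2‑yl}methyl)hept‑2‑enoate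
Conditions: Me3SiOCH2CH2OSiMe3 (1.2 equiv), TMSOTf (5 mol %), CH2Cl2, −78 → −40 °C
Reagents that add atoms: 1,2‑bis(trimethylsilyloxy)ethane, C[Si](C)(C)OCCO[Si](C)(C)C
Why: Noyori ketalisation at low temperature takes the C7 carbonyl, flanked only by CH2 and a slim alkynyl group, while the C3 carbonyl beside the quaternary C4 is too hindered; the silyl cap on the alkyne blocks conjugate addition.

Step 8
Reactants: 11 keto ketal
Product: 12 methyl (2Z,4S)‑3,5,5‑trimethyl‑6‑(trimethylsilyloxy)‑4‑({2‑[(trimethylsilyl)ethynyl]‑1,3‑dioxolan‑2‑yl}methyl)hepta‑2,6‑dienoate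
Conditions: TMSOTf, Et3N, CH2Cl2, 0 °C
Reagents that add atoms: trimethylsilyl trifluoromethanesulfonate, C[Si](C)(C)OS(=O)(=O)C(F)(F)F
Why: Soft enolisation (silyl triflate and amine) silylates the C3 ketone on its only enolisable side, the methyl group, under conditions too weakly basic to remove the γ‑protons of the enoate, C5–H included.

Step 9
Reactants: 12 silyl enol ether
Product: 14 methyl (2Z,4S)‑4‑[(2‑ethynyl‑1,3‑dioxolan‑2‑yl)methyl]‑5‑(1‑hydroxycyclopropyl)‑3,5‑dimethylhex‑2‑enoate, via bis‑silyl cyclopropyl ether 13 (not isolated)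
Conditions: Et2Zn, CH2I2, CH2Cl2, 0 °C → rt; then MeOH, K2CO3, 0 °C → rt
Reagents that add atoms: diiodomethane, ICI
Why: Simmons–Smith cyclopropanation (Furukawa variant) adds the electrophilic zinc carbenoid to the electron‑rich silyl enol ether only, and carbonate in methanol then removes both the O‑silyl and the alkynyl C‑silyl groups.

Step 10
Reactants: 14 cyclopropanol with Z‑enoate and alkynyl ketal arms
Product: 15 methyl (5S,9S,10R)‑7,7‑(ethylenedioxy)‑3‑oxodrim‑8(12)‑en‑11‑oate (trans‑decalin; C3 ketone; C7 dioxolane; C8=C12; equatorial C9 CO2Me cis to the C10 methyl)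
Conditions: Mn(acac)3 (2.2 equiv), degassed EtOH, 0.01 M, 25 → 50 °C
Reagents that add atoms: none
Why: Proposed new method: Mn(acac)3 (trivalent manganese) binds the cyclopropanol as its alkoxide, and one‑electron oxidation with strain‑driven β‑scission gives the C3 ketone and a primary C1 radical, which closes ring A 6‑exo‑trig on the enoate β‑carbon C10; the α‑ester radical at C9 then closes ring B 6‑exo‑dig on the internal alkyne carbon C8, and the C12 vinyl radical takes hydrogen from ethanol, whose radical is oxidised to acetaldehyde by the second equivalent of oxidant. The closest known reaction types are manganese‑mediated opening of cyclopropanols to β‑keto radicals that add to acceptor olefins, and oxidative radical cyclisations that end on an alkyne in ethanol; their combination in a bicyclisation that creates a quaternary centre has not been shown. C10 is controlled by C5: in the chair transition state the C6 arm is equatorial, and because the ester is cis to C5, allylic 1,3‑strain keeps H5 in the enoate plane, so C1 reaches only the face that leaves the C10 methyl axial and anti to H5 (trans fusion). C9 is set in the second closure, where the ester takes the equatorial site away from the axial dioxolane oxygen on C7 and from H5; this is also the more stable epimer. The step needs ring closure to outrun hydrogen capture and 1,5‑hydrogen transfer; the polarity match of the alkyl radical with the enoate, the gem‑dimethyl and ketal groups that fold both chains, and the absence of any acceptor other than the alkyne near the electrophilic C9 radical are relied on for this.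

Step 11
Reactants: 15 keto ester
Product: 17 (3S,5S,9S,10R)‑7,7‑(ethylenedioxy)drim‑8(12)‑ene‑3,11‑diol, via hydroxy ester 16 (not isolated)
Conditions: KBH(s‑Bu)3, THF, −78 °C; then LiAlH4, −78 → 0 °C
Reagents that add atoms: none
Why: Two hydride reductions in sequence: the bulky borohydride attacks the C3 ketone along the equatorial trajectory and sets the axial alcohol (cis to H5, trans to the C10 methyl), and LiAlH4 then reduces the ester to the C11 primary alcohol without touching ketal or alkene.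

Step 12
Reactants: 17 diol
Product: 18 (3S,5S,9S,10R)‑3,11‑bis(tert‑butyldimethylsilyloxy)‑7,7‑(ethylenedioxy)drim‑8(12)‑ene
Conditions: TBSOTf, 2,6‑lutidine, CH2Cl2, −78 → 0 °C
Reagents that add atoms: tert‑butyldimethylsilyl trifluoromethanesulfonate, CC(C)(C)[Si](C)(C)OS(=O)(=O)C(F)(F)F
Why: Silyl ether formation with the silyl triflate and a pyridine base covers both the primary and the hindered axial secondary alcohol, and dioxolane ketals tolerate it at low temperature.

Step 13
Reactants: 18 bis‑silyl ketal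
Product: 19 (3S,5S,9S,10R)‑3,11‑bis(tert‑butyldimethylsilyloxy)drim‑8(12)‑en‑7‑one
Conditions: pyridinium p‑toluenesulfonate, acetone/H2O, 50 °C
Reagents that add atoms: water, O
Why: Acid‑catalysed ketal hydrolysis: the oxocarbenium ion at C7 is allylic, so the ketal opens under mild conditions that both silyl ethers survive.

Step 14
Reactants: 19 α‑methylene ketone
Product: 20 (3S,5S,9S,10R)‑3,11‑bis(tert‑butyldimethylsilyloxy)drima‑6,8(12)‑dien‑7‑yl trifluoromethanesulfonate
Conditions: KN(SiMe3)2, THF, −78 °C; then PhNTf2, −78 → 0 °C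
Reagents that add atoms: N‑phenylbis(trifluoromethanesulfonimide), O=S(=O)(N(c1ccccc1)S(=O)(=O)C(F)(F)F)C(F)(F)F
Why: Kinetic enolisation at C6, the only enolisable position because C8 has no hydrogen, followed by O‑sulfonylation of the cross‑conjugated enolate gives the dienyl triflate (enol triflate formation).

Step 15
Reactants: 20 dienyl triflate
Product: 21 (3S,5S,9R,10R)‑3,11‑bis(tert‑butyldimethylsilyloxy)drima‑6,8(12)‑diene
Conditions: Pd(OAc)2 (cat.), PPh3, n‑Bu3N, HCO2H, DMF, 60 °C
Reagents that add atoms: none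
Why: Palladium‑catalysed formate reduction of a vinyl triflate (oxidative addition to zerovalent palladium, formate exchange, loss of CO2, reductive elimination) replaces OTf by H and leaves the double bond at C6–C7.

Step 16
Reactants: 21 bis‑silyl diene
Product: 22 (3S,5S,9R,10R)‑drima‑6,8(12)‑diene‑3,11‑diol
Conditions: Bu4NF, THF, 25 → 50 °C
Reagents that add atoms: none
Why: Fluoride‑induced desilylation removes both silyl ethers; no coumarin is present yet, so the warming needed for the hindered C3 ether is harmless.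

Step 17
Reactants: 22 diene diol; 23 umbelliferone
Product: 24 7‑{[(1R,4aS,6S,8aR)‑6‑hydroxy‑5,5,8a‑trimethyl‑2‑methylidene‑1,2,4a,5,6,7,8,8a‑octahydronaphthalen‑1‑yl]methoxy}‑2H‑chromen‑2‑one (target)
Conditions: PPh3, DIAD, THF, 0 °C → rt
Reagents that add atoms: none
Why: Mitsunobu etherification: the acidic phenol displaces the oxyphosphonium of the primary C11 alcohol, while the axial C3 alcohol between the gem‑dimethyl group and C2 is too hindered to be activated; no stereocentre is touched.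

Compound list
1 | (S)‑α‑campholenic aldehyde, 2‑[(1S)‑2,2,3‑trimethylcyclopent‑3‑en‑1‑yl]acetaldehyde | O=CC[C@@H]1CC=C(C)C1(C)C | starting material
2 | 2‑[(1S)‑2,2,3‑trimethylcyclopent‑3‑en‑1‑yl]ethenyl trifluoromethanesulfonate (E/Z mixture) | O=S(=O)(OC=C[C@@H]1CC=C(C)C1(C)C)C(F)(F)F | intermediate
3 | lithium 2‑[(1S)‑2,2,3‑trimethylcyclopent‑3‑en‑1‑yl]ethynide | [Li]C#C[C@@H]1CC=C(C)C1(C)C | intermediate
4 | methyl 3‑[(1S)‑2,2,3‑trimethylcyclopent‑3‑en‑1‑yl]prop‑2‑ynoate | COC(=O)C#C[C@@H]1CC=C(C)C1(C)C | intermediate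
5 | methyl (2Z)‑3‑[(1S)‑2,2,3‑trimethylcyclopent‑3‑en‑1‑yl]but‑2‑enoate | COC(=O)/C=C(/C)[C@@H]1CC=C(C)C1(C)C | intermediate
6 | secondary ozonide of 5, methyl (2Z)‑3‑[(3S)‑1,2,2‑trimethyl‑6,7,8‑trioxabicyclo[3.2.1]octan‑3‑yl]but‑2‑enoate (bridgehead configuration not defined) | COC(=O)/C=C(/C)[C@@H]1CC2OOC(C)(O2)C1(C)C | intermediate
7 | methyl (2Z,4S)‑3,5,5‑trimethyl‑6‑oxo‑4‑(2‑oxoethyl)hept‑2‑enoate | O=CC[C@@H](/C(C)=C\C(=O)OC)C(C)(C)C(C)=O | intermediate
8 | trimethylsilylacetylene | C#C[Si](C)(C)C | starting material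
9 | methyl (2Z,4S)‑4‑[2‑hydroxy‑4‑(trimethylsilyl)but‑3‑yn‑1‑yl]‑3,5,5‑trimethyl‑6‑oxohept‑2‑enoate (both C7 epimers) | C[Si](C)(C)C#CC(O)C[C@@H](/C(C)=C\C(=O)OC)C(C)(C)C(C)=O | intermediate
10 | methyl (2Z,4S)‑3,5,5‑trimethyl‑6‑oxo‑4‑[2‑oxo‑4‑(trimethylsilyl)but‑3‑yn‑1‑yl]hept‑2‑enoate | C[Si](C)(C)C#CC(=O)C[C@@H](/C(C)=C\C(=O)OC)C(C)(C)C(C)=O | intermediate
11 | methyl (2Z,4S)‑3,5,5‑trimethyl‑6‑oxo‑4‑({2‑[(trimethylsilyl)ethynyl]‑1,3‑dioxolan‑2‑yl}methyl)hept‑2‑enoate | C[Si](C)(C)C#CC1(OCCO1)C[C@@H](/C(C)=C\C(=O)OC)C(C)(C)C(C)=O | intermediate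
12 | methyl (2Z,4S)‑3,5,5‑trimethyl‑6‑(trimethylsilyloxy)‑4‑({2‑[(trimethylsilyl)ethynyl]‑1,3‑dioxolan‑2‑yl}methyl)hepta‑2,6‑dienoate | C[Si](C)(C)C#CC1(OCCO1)C[C@@H](/C(C)=C\C(=O)OC)C(C)(C)C(=C)O[Si](C)(C)C | intermediate
13 | methyl (2Z,4S)‑3,5‑dimethyl‑5‑[1‑(trimethylsilyloxy)cyclopropyl]‑4‑({2‑[(trimethylsilyl)ethynyl]‑1,3‑dioxolan‑2‑yl}methyl)hex‑2‑enoate | C[Si](C)(C)C#CC1(OCCO1)C[C@@H](/C(C)=C\C(=O)OC)C(C)(C)C1(O[Si](C)(C)C)CC1 | intermediate
14 | methyl (2Z,4S)‑4‑[(2‑ethynyl‑1,3‑dioxolan‑2‑yl)methyl]‑5‑(1‑hydroxycyclopropyl)‑3,5‑dimethylhex‑2‑enoate | C#CC1(OCCO1)C[C@@H](/C(C)=C\C(=O)OC)C(C)(C)C1(O)CC1 | intermediate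
15 | methyl (5S,9S,10R)‑7,7‑(ethylenedioxy)‑3‑oxodrim‑8(12)‑en‑11‑oate | C=C1C2(OCCO2)C[C@@H]3C(C)(C)C(=O)CC[C@@]3(C)[C@@H]1C(=O)OC | intermediate
16 | methyl (3S,5S,9S,10R)‑7,7‑(ethylenedioxy)‑3‑hydroxydrim‑8(12)‑en‑11‑oate (axial 3‑OH) | C=C1C2(OCCO2)C[C@@H]3C(C)(C)[C@@H](O)CC[C@@]3(C)[C@@H]1C(=O)OC | intermediate
17 | (3S,5S,9S,10R)‑7,7‑(ethylenedioxy)drim‑8(12)‑ene‑3,11‑diol | C=C1C2(OCCO2)C[C@@H]3C(C)(C)[C@@H](O)CC[C@@]3(C)[C@@H]1CO | intermediate
18 | (3S,5S,9S,10R)‑3,11‑bis(tert‑butyldimethylsilyloxy)‑7,7‑(ethylenedioxy)drim‑8(12)‑ene | C=C1C2(OCCO2)C[C@@H]3C(C)(C)[C@@H](O[Si](C)(C)C(C)(C)C)CC[C@@]3(C)[C@@H]1CO[Si](C)(C)C(C)(C)C | intermediate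
19 | (3S,5S,9S,10R)‑3,11‑bis(tert‑butyldimethylsilyloxy)drim‑8(12)‑en‑7‑one | C=C1C(=O)C[C@@H]2C(C)(C)[C@@H](O[Si](C)(C)C(C)(C)C)CC[C@@]2(C)[C@@H]1CO[Si](C)(C)C(C)(C)C | intermediate
20 | (3S,5S,9S,10R)‑3,11‑bis(tert‑butyldimethylsilyloxy)drima‑6,8(12)‑dien‑7‑yl trifluoromethanesulfonate | C=C1C(OS(=O)(=O)C(F)(F)F)=C[C@@H]2C(C)(C)[C@@H](O[Si](C)(C)C(C)(C)C)CC[C@@]2(C)[C@@H]1CO[Si](C)(C)C(C)(C)C | intermediate
21 | (3S,5S,9R,10R)‑3,11‑bis(tert‑butyldimethylsilyloxy)drima‑6,8(12)‑diene | C=C1C=C[C@@H]2C(C)(C)[C@@H](O[Si](C)(C)C(C)(C)C)CC[C@@]2(C)[C@@H]1CO[Si](C)(C)C(C)(C)C | intermediate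
22 | (3S,5S,9R,10R)‑drima‑6,8(12)‑diene‑3,11‑diol | C=C1C=C[C@@H]2C(C)(C)[C@@H](O)CC[C@@]2(C)[C@@H]1CO | intermediate
23 | umbelliferone, 7‑hydroxy‑2H‑chromen‑2‑one | Oc1ccc2ccc(=O)oc2c1 | starting material
24 | 7‑{[(1R,4aS,6S,8aR)‑6‑hydroxy‑5,5,8a‑trimethyl‑2‑methylidene‑1,2,4a,5,6,7,8,8a‑octahydronaphthalen‑1‑yl]methoxy}‑2H‑chromen‑2‑one; in drimane locants (3S,5S,9R,10R)‑11‑(2‑oxo‑2H‑chromen‑7‑yloxy)drima‑6,8(12)‑dien‑3‑ol | C=C1C=C[C@@H]2C(C)(C)[C@@H](O)CC[C@@]2(C)[C@@H]1COc1ccc2ccc(=O)oc2c1 | target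

Total step count: 17. Longest linear sequence: 17 steps (1 → 24); compounds 8 and 23 are bought.

Steps most likely to fail

Step 10 (radical bicyclisation). What may go wrong: hydrogen capture from the alcohol by the C1 or C9 radical before ring closure, 1,5‑hydrogen transfer from C5–H to the C1 radical, or further oxidation by trivalent manganese. Fallback, from 14 and back to the route at 15: the cyclopropanol is opened with N‑iodosuccinimide in CH2Cl2 at 0 °C to the β‑iodo ketone methyl (2Z,4S)‑4‑[(2‑ethynyl‑1,3‑dioxolan‑2‑yl)methyl]‑8‑iodo‑3,5,5‑trimethyl‑6‑oxooct‑2‑enoate F1. Slow addition of Bu3SnH with AIBN in benzene at 80 °C then runs the two closures as a reductive chain (iodine abstraction, 6‑exo‑trig, 6‑exo‑dig, hydrogen transfer from tin). The hydrogen donor is kept at low concentration throughout, which cannot be done in an alcohol solvent.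

Step 7 (ketalisation of one of two ketones). What may go wrong: loss of discrimination between the two carbonyl groups, so that C3 is ketalised as well. Fallback, from 10 and back at 11: both carbonyls are ketalised on purpose (ethylene glycol in excess, TsOH, benzene, reflux with water removal) to the bis(dioxolane) methyl (2Z,4S)‑3,5‑dimethyl‑5‑(2‑methyl‑1,3‑dioxolan‑2‑yl)‑4‑({2‑[(trimethylsilyl)ethynyl]‑1,3‑dioxolan‑2‑yl}methyl)hex‑2‑enoate F2. The crowded saturated ketal at C3 is then hydrolysed selectively with pyridinium p‑toluenesulfonate in wet acetone; the alkynyl ketal, whose oxocarbenium ion is destabilised by the alkyne, should survive.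

Step 14 (enol triflate from the α‑methylene ketone). What may go wrong: conjugate addition of the amide base to the exo‑methylene ketone and self‑condensation of the cross‑conjugated enolate in competition with O‑sulfonylation. Fallback, from 19 and back at 21:
- Luche reduction (NaBH4, CeCl3·7H2O, MeOH, −78 °C) gives the allylic alcohol (3S,5S,9S,10R)‑3,11‑bis(tert‑butyldimethylsilyloxy)drim‑8(12)‑en‑7‑ol F3 as either C7 epimer.
- Methyl chloroformate with pyridine and DMAP gives its allylic methyl carbonate F4.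
- Pd(PPh3)4 (zerovalent palladium) in refluxing dioxane ionises the carbonate to the π‑allyl complex, and β‑hydride elimination from C6, the only carbon with hydrogen next to an allyl terminus, gives the diene.

Further compounds
F1 | step 10 | methyl (2Z,4S)‑4‑[(2‑ethynyl‑1,3‑dioxolan‑2‑yl)methyl]‑8‑iodo‑3,5,5‑trimethyl‑6‑oxooct‑2‑enoate | C#CC1(OCCO1)C[C@@H](/C(C)=C\C(=O)OC)C(C)(C)C(=O)CCI
F2 | step 7 | methyl (2Z,4S)‑3,5‑dimethyl‑5‑(2‑methyl‑1,3‑dioxolan‑2‑yl)‑4‑({2‑[(trimethylsilyl)ethynyl]‑1,3‑dioxolan‑2‑yl}methyl)hex‑2‑enoate | C[Si](C)(C)C#CC1(OCCO1)C[C@@H](/C(C)=C\C(=O)OC)C(C)(C)C1(C)OCCO1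
F3 | step 14 | (3S,5S,9S,10R)‑3,11‑bis(tert‑butyldimethylsilyloxy)drim‑8(12)‑en‑7‑ol (C7 epimers) | C=C1C(O)C[C@@H]2C(C)(C)[C@@H](O[Si](C)(C)C(C)(C)C)CC[C@@]2(C)[C@@H]1CO[Si](C)(C)C(C)(C)C
F4 | step 14 | (3S,5S,9S,10R)‑3,11‑bis(tert‑butyldimethylsilyloxy)drim‑8(12)‑en‑7‑yl methyl carbonate (C7 epimers) | C=C1C(OC(=O)OC)C[C@@H]2C(C)(C)[C@@H](O[Si](C)(C)C(C)(C)C)CC[C@@]2(C)[C@@H]1CO[Si](C)(C)C(C)(C)C
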